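A small charge of incoming ligand forces two exchanges to compete for it, and one ratio tells how they divide it.

    complex with two exchanged → over-reaction product (k1 = 1.8 × 10⁻⁴ h⁻¹)
    complex with one exchanged + incoming ligand → leaving ligand + complex with two exchanged (k2 = 1.7 L mol⁻¹ h⁻¹)
    starting complex + incoming ligand → leaving ligand + complex with one exchanged (k3 = 31 L mol⁻¹ h⁻¹)
    starting complex ⇌ dormant form (K4 = 0.55, k4 = 0.30 h⁻¹)
the same everywhere: starting complex 0.11 M; leaving ligand 0.500 equiv; time 4.0 d

| run | incoming ligand |
|---|---|
| amber | 1.00 equiv |
| grey | 2.50 equiv |
1. which of these there is most of at the end, counted by the starting complex in it, amber (complex with one exchanged / complex with two exchanged / starting complex)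
2. which of these there is most of at the end, counted by the starting complex in it, grey (complex with one exchanged / complex with two exchanged / starting complex)
3. final amount of the leader among these, as a percentage of the starting complex charged, in amber
4. final amount of the leader among these, as a percentage of the starting complex charged, in grey

The selectivity factor S is the rate constant of the first exchange, divided by one plus the equilibrium constant of the dormant form, over the rate constant of the second exchange: 11.8. The denominator counts the starting complex and dormant form as one pool. Starting complex has a half-life of 0.20 h by its exchange in amber with ligand as charged, shorter than the 0.820 h relaxation half-life of that equilibrium, so the early ratio can lean towards the bare 18.2.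

Which numbers must be known well? Over-reaction takes 1.71% of complex with two exchanged in 4.0 d, which matters little for amber. Time matters little too in amber: both exchanges use incoming ligand, its 1.00 equiv is less than the 2 equiv they could take, and with ligand as charged the second exchange has a half-life of 0.15 d, so the exchanges can be expected to stop with the ligand well inside 4.0 d. S matters more: the peak of complex with one exchanged along the pool curve is S to the power −1/(S−1), and S off by a factor 2 gives 69.6% or 86.9%.

This peak uses 1.07 equiv of ligand, close to the amber charge. So this reckoning gives amber complex with one exchanged at 79.5%. Grey charges more than the 2 equiv both exchanges need, so it gives complex with two exchanged at 98.3%.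

The forecast says complex with one exchanged at 78.7% for amber, slightly below this peak, and complex with two exchanged at 98.4% for grey, reasoning that “the mix stops mostly at the mono-exchanged complex” with one equivalent.

The simulation gives complex with one exchanged at 79.2% in amber and complex with two exchanged at 98.4% in grey.

Amber stands 0.3 percentage points below the peak that S gave. The neighbour of amber charged with 0.400 equiv takes the same reckoning to a smaller charge. If a charge x is consumed, the pool falls to about one minus x, and complex with two exchanged reaches about (−ln of that pool, minus x)/S, which is 0.942%. That neighbour ends with 0% of its incoming ligand left, 38.6% complex with one exchanged and 0.675% complex with two exchanged.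

(The numbers of this flask were set for the occasion; the flask was simulated.)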